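Ring A (rings lettered A–D from the 2,4,6-trihydroxyphenoxy end) is not attached to ring B by arylation; it is assembled on the ring B oxygen. Its C(OH)–C(OAr)–C(OH) triad is an aryloxymalonyl unit and its CH–C(OH)–CH triad is the acetone unit of a 3-oxopentanedioate. One double Claisen condensation (acylation, then Dieckmann closure) therefore forms both new carbon–carbon bonds of ring A and its aromatic triol. The precursor is the diethyl malonate O-linked to the octabenzylated BCD phenol, itself built by two rounds of para-formyl-activated Ullmann coupling and Baeyer–Villiger oxidation. Ester hydrolysis, decarboxylation and one hydrogenolysis finish the target.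

Key step: step 15

Assumption: the target has no stereocentre, so no configuration has to be set.

Remark: diethyl chloromalonate is used for the O-alkylation instead of the bromo ester, because the bromo ester can transfer bromine to electron-rich phenoxides; the malonate obtained is the same. Ethyl esters are kept on both partners of the key step so that alkoxide exchange is degenerate.

Abbreviations: Bn = benzyl; CD-aryl = 3,5-bis(benzyloxy)-4-[3,4,5-tris(benzyloxy)phenoxy]phenyl; BCD-aryl = 2,3,5-tris(benzyloxy)-4-(CD-aryloxy)phenyl.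

**Route**

Step 1
Reactants: 1 3,4,5-trihydroxybenzaldehyde
Product: 2 3,4,5-tris(benzyloxy)benzaldehyde
Conditions: BnBr, K2CO3, DMF, 60 °C
Reagents that add atoms: benzyl bromide, BrCc1ccccc1
Why: Williamson etherification, in which the three phenoxides displace bromide from benzyl bromide by SN2 while the non-enolisable aldehyde is untouched.

Step 2
Reactants: 2 3,4,5-tris(benzyloxy)benzaldehyde
Product: 4 3,4,5-tris(benzyloxy)phenol, via formate ester 3 (not isolated)
Conditions: mCPBA, CH2Cl2, 0 °C to rt; then K2CO3 (cat.), MeOH, rt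
Reagents that add atoms: mCPBA, OOC(=O)c1cccc(Cl)c1
Why: Baeyer–Villiger oxidation in its Dakin-type sense, in which the electron-rich aryl group migrates to give formate 3 and base-catalysed methanolysis then frees the phenol.

Step 3
Reactants: 5 4-bromo-3,5-dimethoxybenzaldehyde
Product: 6 4-bromo-3,5-dihydroxybenzaldehyde
Conditions: BBr3, CH2Cl2, −78 °C to rt; then H2O
Reagents that add atoms: none
Why: Lewis-acid ether cleavage, in which BBr3 complexes each methoxy oxygen and bromide removes the methyl group by SN2, the aldehyde being regenerated from its boron adduct on aqueous work-up.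

Step 4
Reactants: 6 4-bromo-3,5-dihydroxybenzaldehyde
Product: 7 3,5-bis(benzyloxy)-4-bromobenzaldehyde
Conditions: BnBr, K2CO3, DMF, 60 °C
Reagents that add atoms: benzyl bromide, BrCc1ccccc1
Why: Williamson etherification of both phenols, with the aryl bromide inert to carbonate.

Step 5
Reactants: 4 3,4,5-tris(benzyloxy)phenol; 7 3,5-bis(benzyloxy)-4-bromobenzaldehyde
Product: 8 3,5-bis(benzyloxy)-4-[3,4,5-tris(benzyloxy)phenoxy]benzaldehyde
Conditions: CuI (10 mol%), picolinic acid (20 mol%), K3PO4, DMSO, 90 °C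
Reagents that add atoms: none
Why: Ullmann-type copper-catalysed O-arylation, in which the para formyl group activates the C–Br bond of 7 against the two flanking benzyloxy groups, phenol 4 has both ortho positions free, and the picolinic acid system is one used for ortho,ortho'-disubstituted aryl halides.

Step 6
Reactants: 8 3,5-bis(benzyloxy)-4-[3,4,5-tris(benzyloxy)phenoxy]benzaldehyde
Product: 10 3,5-bis(benzyloxy)-4-[3,4,5-tris(benzyloxy)phenoxy]phenol, via formate ester 9 (not isolated)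
Conditions: mCPBA, CH2Cl2, 0 °C to rt; then K2CO3 (cat.), MeOH/THF, rt
Reagents that add atoms: mCPBA, OOC(=O)c1cccc(Cl)c1
Why: Baeyer–Villiger oxidation as in step 2, where the para aryloxy donor favours aryl over hydride migration and the diaryl and benzyl ethers are inert to the peracid.

Step 7
Reactants: 11 2-bromoresorcinol (2-bromobenzene-1,3-diol)
Product: 13 3-bromo-2,4-dihydroxybenzaldehyde, via iminium salt 12 (not isolated)
Conditions: POCl3, DMF, MeCN, −10 °C to rt; then H2O, 50 °C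
Reagents that add atoms: N,N-dimethylformamide, CN(C)C=O; water, O
Why: Vilsmeier–Haack formylation, in which the chloroiminium ion attacks C4 (ortho to one hydroxyl and para to the other; C6 is equivalent and C2 is blocked by bromine) and water hydrolyses iminium salt 12.

Step 8
Reactants: 13 3-bromo-2,4-dihydroxybenzaldehyde
Product: 14 2,4-bis(benzyloxy)-3-bromobenzaldehyde
Conditions: BnBr, K2CO3, DMF, 60 °C
Reagents that add atoms: benzyl bromide, BrCc1ccccc1
Why: Williamson etherification, in which the chelated 2-hydroxyl is also alkylated in warm DMF with excess reagent.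

Step 9
Reactants: 14 2,4-bis(benzyloxy)-3-bromobenzaldehyde
Product: 16 2,4-bis(benzyloxy)-3-bromophenol, via formate ester 15 (not isolated)
Conditions: mCPBA, CH2Cl2, 0 °C to rt; then K2CO3 (cat.), MeOH, rt
Reagents that add atoms: mCPBA, OOC(=O)c1cccc(Cl)c1
Why: Baeyer–Villiger oxidation, made fast by the ortho and para alkoxy groups that promote aryl migration.

Step 10
Reactants: 16 2,4-bis(benzyloxy)-3-bromophenol
Product: 17 3,5-bis(benzyloxy)-4-bromo-2-hydroxybenzaldehyde
Conditions: MgCl2, Et3N, (CH2O)n, MeCN, reflux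
Reagents that add atoms: paraformaldehyde (as formaldehyde), C=O
Why: Magnesium-mediated ortho-formylation of a phenol (Casnati–Skattebøl reaction), in which the magnesium phenoxide delivers formaldehyde to C6, the only free ortho carbon, and a second formaldehyde oxidises the benzylic alkoxide by hydride transfer.

Step 11
Reactants: 17 3,5-bis(benzyloxy)-4-bromo-2-hydroxybenzaldehyde
Product: 18 2,3,5-tris(benzyloxy)-4-bromobenzaldehyde
Conditions: BnBr, K2CO3, DMF, 60 °C
Reagents that add atoms: benzyl bromide, BrCc1ccccc1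
Why: Williamson etherification of the salicylaldehyde hydroxyl.

Step 12
Reactants: 10 3,5-bis(benzyloxy)-4-[3,4,5-tris(benzyloxy)phenoxy]phenol; 18 2,3,5-tris(benzyloxy)-4-bromobenzaldehyde
Product: 19 2,3,5-tris(benzyloxy)-4-(CD-aryloxy)benzaldehyde
Conditions: CuI (10 mol%), picolinic acid (20 mol%), K3PO4, DMSO, 90–100 °C
Reagents that add atoms: none
Why: Ullmann-type copper-catalysed O-arylation as in step 5, with the bromide of 18 para to the formyl group and phenol 10 free of ortho substituents, so that the hindrance lies only on the electrophile.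

Step 13
Reactants: 19 2,3,5-tris(benzyloxy)-4-(CD-aryloxy)benzaldehyde
Product: 21 2,3,5-tris(benzyloxy)-4-(CD-aryloxy)phenol (BCD-aryl–OH), via formate ester 20 (not isolated)
Conditions: mCPBA, CH2Cl2, 0 °C to rt; then K2CO3 (cat.), MeOH/THF, rt
Reagents that add atoms: mCPBA, OOC(=O)c1cccc(Cl)c1
Why: Baeyer–Villiger oxidation, where the ortho benzyloxy and para aryloxy groups direct aryl migration and the new hydroxyl appears exactly on the ring B carbon that must carry ring A.

Step 14
Reactants: 21 2,3,5-tris(benzyloxy)-4-(CD-aryloxy)phenol; 22 diethyl chloromalonate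
Product: 23 diethyl 2-(BCD-aryloxy)malonate
Conditions: K2CO3, acetone, reflux
Reagents that add atoms: none
Why: Williamson-type SN2 O-alkylation of the phenoxide at the doubly carbonyl-activated secondary chloride, a reaction used for aryloxymalonates of ortho-alkoxyphenols.

Step 15
Reactants: 23 diethyl 2-(BCD-aryloxy)malonate; 24 diethyl 3-oxopentanedioate
Product: 26 diethyl 2,4,6-trihydroxy-5-(BCD-aryloxy)benzene-1,3-dicarboxylate, via acyclic diketo triester 25 (not isolated)
Conditions: NaOEt, diglyme, 140 °C (EtOH distilled off, Ar); then aq. HCl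
Reagents that add atoms: none
Why: Proposed new method: the sodium enolate of 24 should be C-acylated at one methylene by an ester group of 23 (directly, or through the aryloxy ketene that the malonate enolate can shed on heating) to give 25, whose second methylene carbanion then attacks the remaining malonate ester in a Dieckmann closure (6-exo-trig), and the cyclic trione enolises to the aromatic triol. The closest known reaction is the sodium-mediated Claisen–Dieckmann condensation of diethyl malonate with diethyl 3-oxopentanedioate to diethyl 2,4,6-trihydroxybenzene-1,3-dicarboxylate; a malonate carrying an aryloxy group on its central carbon has not been used as the bis-electrophile. No stereocentre is formed. The step needs only chemoselectivity, C-acylation and carbocyclisation in preference to O-acylation to a 4-hydroxypyran-2-one, which the fully enolate-forming medium and the stability of the aromatic phenoxide should favour; both partners are symmetric, so no regiochemical question arises. Distilling out ethanol drives both condensations forward, and the benzyl and diaryl ethers are inert to alkoxide.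

Step 16
Reactants: 26 diethyl 2,4,6-trihydroxy-5-(BCD-aryloxy)benzene-1,3-dicarboxylate
Product: 28 2-(BCD-aryloxy)benzene-1,3,5-triol, via dicarboxylic acid 27 (not isolated)
Conditions: KOH, EtOH/H2O/1,4-dioxane (degassed), reflux; then aq. HCl to pH 2, 80 °C
Reagents that add atoms: none
Why: Saponification followed by decarboxylation of a 2,4,6-trihydroxybenzenedicarboxylic acid, which loses CO2 readily through ipso protonation of the electron-rich ring (its keto tautomer is a β-keto acid), while benzyl and diaryl ethers survive hot alkali and dilute acid.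

Step 17
Reactants: 28 2-(BCD-aryloxy)benzene-1,3,5-triol
Product: 29 2-{2,3,5-trihydroxy-4-[3,5-dihydroxy-4-(3,4,5-trihydroxyphenoxy)phenoxy]phenoxy}benzene-1,3,5-triol (target)
Conditions: H2 (1 atm), 10% Pd/C, THF/MeOH, rt; work-up under Ar
Reagents that add atoms: none
Why: Hydrogenolysis of the eight benzyl aryl ethers over palladium on carbon, under which diaryl ether bonds and phenolic rings are not reduced at ambient pressure.

**Compound list**

1 | 3,4,5-trihydroxybenzaldehyde | O=Cc1cc(O)c(O)c(O)c1 | starting material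
2 | 3,4,5-tris(benzyloxy)benzaldehyde | O=Cc1cc(OCc2ccccc2)c(OCc2ccccc2)c(OCc2ccccc2)c1 | intermediate
3 | 3,4,5-tris(benzyloxy)phenyl formate | O=COc1cc(OCc2ccccc2)c(OCc2ccccc2)c(OCc2ccccc2)c1 | intermediate (not isolated)
4 | 3,4,5-tris(benzyloxy)phenol | Oc1cc(OCc2ccccc2)c(OCc2ccccc2)c(OCc2ccccc2)c1 | intermediate
5 | 4-bromo-3,5-dimethoxybenzaldehyde | COc1cc(C=O)cc(OC)c1Br | starting material
6 | 4-bromo-3,5-dihydroxybenzaldehyde | O=Cc1cc(O)c(Br)c(O)c1 | intermediate
7 | 3,5-bis(benzyloxy)-4-bromobenzaldehyde | O=Cc1cc(OCc2ccccc2)c(Br)c(OCc2ccccc2)c1 | intermediate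
8 | 3,5-bis(benzyloxy)-4-[3,4,5-tris(benzyloxy)phenoxy]benzaldehyde | O=Cc1cc(OCc2ccccc2)c(Oc2cc(OCc3ccccc3)c(OCc3ccccc3)c(OCc3ccccc3)c2)c(OCc2ccccc2)c1 | intermediate
9 | 3,5-bis(benzyloxy)-4-[3,4,5-tris(benzyloxy)phenoxy]phenyl formate | O=COc1cc(OCc2ccccc2)c(Oc2cc(OCc3ccccc3)c(OCc3ccccc3)c(OCc3ccccc3)c2)c(OCc2ccccc2)c1 | intermediate (not isolated)
10 | 3,5-bis(benzyloxy)-4-[3,4,5-tris(benzyloxy)phenoxy]phenol | Oc1cc(OCc2ccccc2)c(Oc2cc(OCc3ccccc3)c(OCc3ccccc3)c(OCc3ccccc3)c2)c(OCc2ccccc2)c1 | intermediate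
11 | 2-bromoresorcinol (2-bromobenzene-1,3-diol) | Oc1cccc(O)c1Br | starting material
12 | (3-bromo-2,4-dihydroxybenzylidene)dimethyliminium chloride | C[N+](C)=Cc1ccc(O)c(Br)c1O.[Cl-] | intermediate (not isolated)
13 | 3-bromo-2,4-dihydroxybenzaldehyde | O=Cc1ccc(O)c(Br)c1O | intermediate
14 | 2,4-bis(benzyloxy)-3-bromobenzaldehyde | O=Cc1ccc(OCc2ccccc2)c(Br)c1OCc1ccccc1 | intermediate
15 | 2,4-bis(benzyloxy)-3-bromophenyl formate | O=COc1ccc(OCc2ccccc2)c(Br)c1OCc1ccccc1 | intermediate (not isolated)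
16 | 2,4-bis(benzyloxy)-3-bromophenol | Oc1ccc(OCc2ccccc2)c(Br)c1OCc1ccccc1 | intermediate
17 | 3,5-bis(benzyloxy)-4-bromo-2-hydroxybenzaldehyde | O=Cc1cc(OCc2ccccc2)c(Br)c(OCc2ccccc2)c1O | intermediate
18 | 2,3,5-tris(benzyloxy)-4-bromobenzaldehyde | O=Cc1cc(OCc2ccccc2)c(Br)c(OCc2ccccc2)c1OCc1ccccc1 | intermediate
19 | 2,3,5-tris(benzyloxy)-4-{3,5-bis(benzyloxy)-4-[3,4,5-tris(benzyloxy)phenoxy]phenoxy}benzaldehyde | O=Cc1cc(OCc2ccccc2)c(Oc2cc(OCc3ccccc3)c(Oc3cc(OCc4ccccc4)c(OCc4ccccc4)c(OCc4ccccc4)c3)c(OCc3ccccc3)c2)c(OCc2ccccc2)c1OCc1ccccc1 | intermediate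
20 | 2,3,5-tris(benzyloxy)-4-{3,5-bis(benzyloxy)-4-[3,4,5-tris(benzyloxy)phenoxy]phenoxy}phenyl formate | O=COc1cc(OCc2ccccc2)c(Oc2cc(OCc3ccccc3)c(Oc3cc(OCc4ccccc4)c(OCc4ccccc4)c(OCc4ccccc4)c3)c(OCc3ccccc3)c2)c(OCc2ccccc2)c1OCc1ccccc1 | intermediate (not isolated)
21 | 2,3,5-tris(benzyloxy)-4-{3,5-bis(benzyloxy)-4-[3,4,5-tris(benzyloxy)phenoxy]phenoxy}phenol | Oc1cc(OCc2ccccc2)c(Oc2cc(OCc3ccccc3)c(Oc3cc(OCc4ccccc4)c(OCc4ccccc4)c(OCc4ccccc4)c3)c(OCc3ccccc3)c2)c(OCc2ccccc2)c1OCc1ccccc1 | intermediate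
22 | diethyl chloromalonate | CCOC(=O)C(Cl)C(=O)OCC | starting material
23 | diethyl 2-(BCD-aryloxy)malonate | CCOC(=O)C(Oc1cc(OCc2ccccc2)c(Oc2cc(OCc3ccccc3)c(Oc3cc(OCc4ccccc4)c(OCc4ccccc4)c(OCc4ccccc4)c3)c(OCc3ccccc3)c2)c(OCc2ccccc2)c1OCc1ccccc1)C(=O)OCC | intermediate
24 | diethyl 3-oxopentanedioate | CCOC(=O)CC(=O)CC(=O)OCC | starting material
25 | diethyl 2-(BCD-aryloxy)-4-(ethoxycarbonyl)-3,5-dioxoheptanedioate (mixture of stereoisomers and enol forms) | CCOC(=O)CC(=O)C(C(=O)OCC)C(=O)C(Oc1cc(OCc2ccccc2)c(Oc2cc(OCc3ccccc3)c(Oc3cc(OCc4ccccc4)c(OCc4ccccc4)c(OCc4ccccc4)c3)c(OCc3ccccc3)c2)c(OCc2ccccc2)c1OCc1ccccc1)C(=O)OCC | intermediate (not isolated)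
26 | diethyl 2,4,6-trihydroxy-5-(BCD-aryloxy)benzene-1,3-dicarboxylate | CCOC(=O)c1c(O)c(Oc2cc(OCc3ccccc3)c(Oc3cc(OCc4ccccc4)c(Oc4cc(OCc5ccccc5)c(OCc5ccccc5)c(OCc5ccccc5)c4)c(OCc4ccccc4)c3)c(OCc3ccccc3)c2OCc2ccccc2)c(O)c(C(=O)OCC)c1O | intermediate
27 | 2,4,6-trihydroxy-5-(BCD-aryloxy)benzene-1,3-dicarboxylic acid | OC(=O)c1c(O)c(Oc2cc(OCc3ccccc3)c(Oc3cc(OCc4ccccc4)c(Oc4cc(OCc5ccccc5)c(OCc5ccccc5)c(OCc5ccccc5)c4)c(OCc4ccccc4)c3)c(OCc3ccccc3)c2OCc2ccccc2)c(O)c(C(=O)O)c1O | intermediate (not isolated)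
28 | 2-(BCD-aryloxy)benzene-1,3,5-triol | Oc1cc(O)c(Oc2cc(OCc3ccccc3)c(Oc3cc(OCc4ccccc4)c(Oc4cc(OCc5ccccc5)c(OCc5ccccc5)c(OCc5ccccc5)c4)c(OCc4ccccc4)c3)c(OCc3ccccc3)c2OCc2ccccc2)c(O)c1 | intermediate
29 | 2-{2,3,5-trihydroxy-4-[3,5-dihydroxy-4-(3,4,5-trihydroxyphenoxy)phenoxy]phenoxy}benzene-1,3,5-triol | Oc1cc(O)c(Oc2cc(O)c(Oc3cc(O)c(Oc4cc(O)c(O)c(O)c4)c(O)c3)c(O)c2O)c(O)c1 | target

**Step count and risks**

Total step count: 17. Longest linear sequence: 11 steps (steps 7 to 17, from 2-bromoresorcinol 11).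

Steps most likely to fail:

1. Step 15 (key step). The condensation may stop at the open-chain adduct, turn to O-acylation and lactonisation, or be outrun by self-condensation of the ketodiester at the temperature needed. The fallback sets out from phenol 21 and comes back to the route at target 29, using only reactions already in the route. Phenol 21 would be coupled with bromide 7 (CuI, picolinic acid, K3PO4, DMSO, 90 °C) to give 3,5-bis(benzyloxy)-4-(BCD-aryloxy)benzaldehyde F1. Baeyer–Villiger oxidation with mCPBA would give 3,5-bis(benzyloxy)-4-(BCD-aryloxy)phenyl formate F2, and methanolysis (cat. K2CO3, MeOH) would give 3,5-bis(benzyloxy)-4-(BCD-aryloxy)phenol F3. Hydrogenolysis of its ten benzyl ethers (H2, Pd/C) should deliver 29. This coupling is more hindered than steps 5 and 12, since phenol 21 carries one ortho benzyloxy group.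

2. Step 12. Substitution at the bromide flanked by two benzyloxy groups may be too slow, so that hydrodebromination of 18 and oxidative loss of the electron-rich phenoxide take over. The fallback reverses the polarity of the coupling; it sets out from 18 and 10 and comes back at 19. Bromide 18 would be converted by palladium-catalysed hydroxylation (Pd2(dba)3, tBuXPhos, KOH, 1,4-dioxane/H2O, 80 °C) into 2,3,5-tris(benzyloxy)-4-hydroxybenzaldehyde F4. Phenol 10 would be turned with Tf2O and pyridine into 3,5-bis(benzyloxy)-4-[3,4,5-tris(benzyloxy)phenoxy]phenyl trifluoromethanesulfonate F5, and palladium-catalysed borylation (B2(OH)4, Pd(OAc)2, XPhos, KOAc, EtOH, 80 °C) would give {3,5-bis(benzyloxy)-4-[3,4,5-tris(benzyloxy)phenoxy]phenyl}boronic acid F6. Chan–Lam coupling of F4 with F6 (Cu(OAc)2, pyridine, 4 Å molecular sieves, CH2Cl2, air, rt) would then give 19.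

3. Step 5. The failure mode is the same as in step 12, slow substitution at the hindered bromide with competing reduction. The fallback is the same polarity reversal; it sets out from 7 and 4 and comes back at 8. Bromide 7 would be hydroxylated (Pd2(dba)3, tBuXPhos, KOH, 1,4-dioxane/H2O, 80 °C) to 3,5-bis(benzyloxy)-4-hydroxybenzaldehyde F7. Phenol 4 would be converted with Tf2O and pyridine into 3,4,5-tris(benzyloxy)phenyl trifluoromethanesulfonate F8 and borylated (B2(OH)4, Pd(OAc)2, XPhos, KOAc, EtOH, 80 °C) to [3,4,5-tris(benzyloxy)phenyl]boronic acid F9. Chan–Lam coupling of F7 with F9 (Cu(OAc)2, pyridine, 4 Å molecular sieves, CH2Cl2, air, rt) would give 8.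

**Further compounds**

F1 | step 15 | 3,5-bis(benzyloxy)-4-(BCD-aryloxy)benzaldehyde | O=Cc1cc(OCc2ccccc2)c(Oc2cc(OCc3ccccc3)c(Oc3cc(OCc4ccccc4)c(Oc4cc(OCc5ccccc5)c(OCc5ccccc5)c(OCc5ccccc5)c4)c(OCc4ccccc4)c3)c(OCc3ccccc3)c2OCc2ccccc2)c(OCc2ccccc2)c1
F2 | step 15 | 3,5-bis(benzyloxy)-4-(BCD-aryloxy)phenyl formate | O=COc1cc(OCc2ccccc2)c(Oc2cc(OCc3ccccc3)c(Oc3cc(OCc4ccccc4)c(Oc4cc(OCc5ccccc5)c(OCc5ccccc5)c(OCc5ccccc5)c4)c(OCc4ccccc4)c3)c(OCc3ccccc3)c2OCc2ccccc2)c(OCc2ccccc2)c1
F3 | step 15 | 3,5-bis(benzyloxy)-4-(BCD-aryloxy)phenol | Oc1cc(OCc2ccccc2)c(Oc2cc(OCc3ccccc3)c(Oc3cc(OCc4ccccc4)c(Oc4cc(OCc5ccccc5)c(OCc5ccccc5)c(OCc5ccccc5)c4)c(OCc4ccccc4)c3)c(OCc3ccccc3)c2OCc2ccccc2)c(OCc2ccccc2)c1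
F4 | step 12 | 2,3,5-tris(benzyloxy)-4-hydroxybenzaldehyde | O=Cc1cc(OCc2ccccc2)c(O)c(OCc2ccccc2)c1OCc1ccccc1
F5 | step 12 | 3,5-bis(benzyloxy)-4-[3,4,5-tris(benzyloxy)phenoxy]phenyl trifluoromethanesulfonate | O=S(=O)(Oc1cc(OCc2ccccc2)c(Oc2cc(OCc3ccccc3)c(OCc3ccccc3)c(OCc3ccccc3)c2)c(OCc2ccccc2)c1)C(F)(F)F
F6 | step 12 | {3,5-bis(benzyloxy)-4-[3,4,5-tris(benzyloxy)phenoxy]phenyl}boronic acid | OB(O)c1cc(OCc2ccccc2)c(Oc2cc(OCc3ccccc3)c(OCc3ccccc3)c(OCc3ccccc3)c2)c(OCc2ccccc2)c1
F7 | step 5 | 3,5-bis(benzyloxy)-4-hydroxybenzaldehyde | O=Cc1cc(OCc2ccccc2)c(O)c(OCc2ccccc2)c1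
F8 | step 5 | 3,4,5-tris(benzyloxy)phenyl trifluoromethanesulfonate | O=S(=O)(Oc1cc(OCc2ccccc2)c(OCc2ccccc2)c(OCc2ccccc2)c1)C(F)(F)F
F9 | step 5 | [3,4,5-tris(benzyloxy)phenyl]boronic acid | OB(O)c1cc(OCc2ccccc2)c(OCc2ccccc2)c(OCc2ccccc2)c1
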